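**Remark on the chemistry.** The target SMILES contains no stereocentre and its diaryl ether axes are not configurationally stable, so the compound is achiral and "single enantiomer" adds no requirement. Aldehyde 1 and triether 6 are taken as purchasable.

## The problem

- Target 17 is built from four oxygenated benzene rings. Ring B (atoms B1–B6) carries the 2,4,6-trihydroxyphenoxy ring A on the oxygen at B1, hydrogen at B2, free hydroxyls at B3 and B5, and two identical 3,4,5-trihydroxyphenoxy rings C and D on the oxygens at B4 and B6.
- The three diaryl ether bonds are the whole connectivity problem. B4–O lies between two hydroxyls, B6–O between a hydroxyl and the ring-A ether, and the ring-A ether carbon between two hydroxyls. Every aryl–O bond therefore joins two very electron-rich rings and is flanked by ortho oxygens, the worst case for copper-mediated or SNAr etherification.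
- Ring B is pentaoxygenated and its five oxygens must be told apart: two stay free and three carry two different kinds of aryl group at fixed positions.
- No stereocontrol is needed.
- The sensitive groups are the eleven phenols, among them two pyrogallol units, which are oxidised by air in neutral or basic solution. The last deprotection must be neutral and reductive.
- The enabling feature: the oxygens at B1, B3 and B5 stand in a 1,3,5 relation, and B2, B4 and B6 between them carry H, OAr and OAr. Ring B is thus the enol form of a cyclohexane-1,3,5-trione (a triketide).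
- In that form B4–B5(=O)–B6 is an α,α′-bis(aryloxy) ketone, made C2-symmetric by the identity of rings C and D. B1–B2–B3 is a three-carbon acyl unit whose B1 is at the carboxylic acid oxidation level and can carry the ring-A oxygen as an ynol ether. All three diaryl ethers can therefore be made as ordinary alkyl aryl or alkynyl aryl ethers before ring B exists.

## Retrosynthesis

**17 ⇒ 16.** The nine O–benzyl bonds on rings A, C and D are cut. Benzyl is chosen over methyl because hydrogenolysis is neutral and leaves the polyphenol in a filtrate that needs no aqueous work-up. The precursor 16 already has B3–OH and B5–OH free, so no protecting group is ever placed on ring B.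

**16 ⇒ 15 ⇒ 5 + 14 (key disconnection).** Two C–C bonds of ring B are cut: B3–B4 (Dieckmann acylation) and B1–B6 (conjugate addition). This gives the C2-symmetric ketone 5 (B4–B5–B6 with rings C and D) and the ynoate 14 (B1–B2–B3 with ring A on B1).
- Against cutting the three aryl–O bonds: this cut needs no hindered arylation and no pentaoxygenated benzene building block.
- Against a ring-B cut that uses a symmetric malonyl partner: here the B1 oxygen arrives already arylated, so three ring-B hydroxyls never have to be differentiated.
- Simplification: both precursors are acyclic at the future ring B and neither contains a diaryl ether.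
- Demands on the forward reaction: addition of the enolate of 5 to C3 of 14 only, ring closure of 15 through carbon and not oxygen, and aromatisation.

**5 ⇒ 3 + 4, 3 ⇒ 1.** The two CH2–O bonds of 5 are cut to phenol 3 and 1,3-dichloroacetone 4. These bonds become the hindered B4–O and B6–O ethers of the target, but at this stage they are plain Williamson bonds. Phenol 3 comes from aldehyde 1 by aryl migration to oxygen through formate 2.

**14 ⇒ 13 ⇒ 11 ⇒ 10 ⇒ 8 ⇒ 6.** The ester carbon (future B3) is cut from acetylide 13. The alkynyl–O bond (future A-ring ether at B1) is traced through chloroalkyne 12 and dichlorovinyl ether 11 to phenol 10. Phenol 10 comes from aldehyde 8 (through formate 9), and 8 from the C3-symmetric triether 6 by formylation through iminium salt 7. The most hindered ether of the target is thus made by addition of a phenoxide to a linear two-carbon electrophile.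

## Roads not taken

**Alternative 1: three Ullmann etherifications on a preformed ring B (the obvious route).**
- Cut: the aryl–O bonds at B1, B4 and B6.
- Forward: 2,4-dibromo-3,5-bis(benzyloxy)phenol A1 is coupled through its OH with 2-bromo-1,3,5-tris(benzyloxy)benzene A2 to give diaryl ether A3. The two bromides of A3 are then coupled with phenol 3 to the undecabenzyl ether A4, which is hydrogenolysed.
- Why the chosen plan is better: A1 is itself a fully substituted, regiodefined benzene that needs its own multistep synthesis. All three couplings use electron-rich aryl bromides with two ortho oxygens, the slowest class for copper and one prone to reduction of the C–Br bond. The two bromides of A3 flank the same carbon, so the second coupling is more hindered than the first. This is three separate difficult events against one ring construction.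

**Alternative 2: SNAr on a formyl-activated fluoroarene, then Dakin oxidation.**
- Cut: B4–O and B6–O by SNAr, with B3–OH and B5–OH arising from formyl groups.
- Forward: 2,4-difluoro-5-[2,4,6-tris(benzyloxy)phenoxy]benzene-1,3-dicarbaldehyde A5 reacts twice with the phenoxide of 3 to give dialdehyde A6. A double Baeyer–Villiger oxidation and hydrolysis gives 16.
- Why the chosen plan is better: B1 is meta to both formyl groups, so the ring-A ether cannot be made by SNAr and still needs a hindered Ullmann coupling. A5 is not available, and placing two fluorines, two formyl groups and an aryloxy group on one ring is a longer run-up than the whole chosen route. The strategy remains "substitute a preformed arene".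

**Alternative 3: biomimetic oxidative C–O coupling.**
- Cut: B4–O and B6–O as phenoxy radical couplings.
- Forward: the diphlorethol-type dimer A7 and benzene-1,2,3,5-tetrol A8 are oxidised anodically or with a vanadium haloperoxidase mimic, so that oxygen radicals of A8 attack the free ring positions of A7.
- Why the chosen plan is better: every ring has several nucleophilic C–H sites and several hydroxyls, and radical coupling gives C–C as well as C–O links with no element that directs attack to B4 and B6 over B2. The pyrogallol rings of A8 and of the product are oxidised at lower potential than the phloroglucinol rings that must react, so the product is consumed as it forms.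

Key step: step 7

## Route

**Step 1**
Reactants: 1 3,4,5-tris(benzyloxy)benzaldehyde
Product: 3 3,4,5-tris(benzyloxy)phenol, via 3,4,5-tris(benzyloxy)phenyl formate 2 (not isolated)
Conditions: mCPBA, CH2Cl2, 0 °C → rt; aq. Na2SO3 wash; then KOH, MeOH/THF, 0 °C, Ar; dilute HCl
Reagents that add atoms: mCPBA, OOC(=O)c1cccc(Cl)c1
Why: Baeyer–Villiger oxidation of a para-alkoxybenzaldehyde (Dakin-type): the electron-rich aryl group migrates to oxygen to give formate 2, which hydroxide cleaves after the excess peracid has been destroyed.

**Step 2**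
Reactants: 3 3,4,5-tris(benzyloxy)phenol (2 equiv); 4 1,3-dichloroacetone
Product: 5 1,3-bis[3,4,5-tris(benzyloxy)phenoxy]propan-2-one
Conditions: K2CO3, KI (cat.), acetone, reflux
Reagents that add atoms: none
Why: Double Williamson etherification; the α-chloroketone carbons of 4 are highly SN2-reactive under iodide catalysis, and carbonate is too weak a base to enolise the product to a harmful extent.

**Step 3**
Reactants: 6 1,3,5-tris(benzyloxy)benzene
Product: 8 2,4,6-tris(benzyloxy)benzaldehyde, via N-[2,4,6-tris(benzyloxy)benzylidene]-N-methylmethanaminium chloride 7 (not isolated)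
Conditions: POCl3, DMF, 0 → 60 °C; then H2O, 50 °C
Reagents that add atoms: N,N-dimethylformamide, CN(C)C=O; water, O
Why: Vilsmeier–Haack formylation; the three ring C–H positions of 6 are equivalent and doubly activated, and the iminium group of 7 deactivates the ring against a second attack.

**Step 4**
Reactants: 8 2,4,6-tris(benzyloxy)benzaldehyde
Product: 10 2,4,6-tris(benzyloxy)phenol, via 2,4,6-tris(benzyloxy)phenyl formate 9 (not isolated)
Conditions: mCPBA, CH2Cl2, 0 °C → rt; aq. Na2SO3 wash; then KOH, MeOH/THF, 0 °C, Ar; dilute HCl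
Reagents that add atoms: mCPBA, OOC(=O)c1cccc(Cl)c1
Why: Baeyer–Villiger oxidation/hydrolysis (Dakin-type); two ortho and one para oxygen make aryl migration far faster than hydride migration, and formate 9 masks the oxidisable phenol until the peracid is quenched.

**Step 5**
Reactants: 10 2,4,6-tris(benzyloxy)phenol
Product: 11 1,3,5-tris(benzyloxy)-2-{[(E)-1,2-dichloroethenyl]oxy}benzene
Conditions: trichloroethylene, K2CO3, DMF, 70 °C, Ar
Reagents that add atoms: trichloroethylene, ClC=C(Cl)Cl
Why: Base converts trichloroethylene into dichloroacetylene, to which the phenoxide adds in anti fashion to give the (E)-dichlorovinyl ether; the linear electrophile tolerates the two ortho benzyloxy groups.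

**Step 6**
Reactants: 11 1,3,5-tris(benzyloxy)-2-{[(E)-1,2-dichloroethenyl]oxy}benzene
Product: 14 methyl 3-[2,4,6-tris(benzyloxy)phenoxy]prop-2-ynoate, via 1,3,5-tris(benzyloxy)-2-[(chloroethynyl)oxy]benzene 12 (not isolated), via lithium [2,4,6-tris(benzyloxy)phenoxy]acetylide 13 (not isolated)
Conditions: n-BuLi (2.2 equiv), THF, −78 → −40 °C; then cannulation into ClCO2Me, THF, −78 → 0 °C
Reagents that add atoms: methyl chloroformate, COC(Cl)=O
Why: The first equivalent of n-BuLi removes the vinyl proton and LiCl is lost to give chloroalkyne 12, the second effects Cl/Li exchange to acetylide 13, and inverse addition to the chloroformate gives the ynoate by C-acylation; aryl benzyl ethers are inert to n-BuLi at −78 °C on this time scale.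

**Step 7**
Reactants: 5 1,3-bis[3,4,5-tris(benzyloxy)phenoxy]propan-2-one; 14 methyl 3-[2,4,6-tris(benzyloxy)phenoxy]prop-2-ynoate
Product: 16 5-[2,4,6-tris(benzyloxy)phenoxy]-2,4-bis[3,4,5-tris(benzyloxy)phenoxy]benzene-1,3-diol, via methyl (E)-5-oxo-3-[2,4,6-tris(benzyloxy)phenoxy]-4,6-bis[3,4,5-tris(benzyloxy)phenoxy]hex-2-enoate 15 (not isolated)
Conditions: NaHMDS (1.0 equiv), THF, −78 °C; slow addition of 14 (1.0 equiv), −78 → 0 °C; then t-BuOH (2 equiv), 0 → 55 °C, Ar; degassed AcOH
Reagents that add atoms: none
Why: Proposed new method: the sodium enolate of C2-symmetric 5 should add through carbon (future B6) to C3 of ynoate 14, the only electrophilic alkyne carbon because it is β to the ester, to give 15 as its stabilised dienolate (Michael addition). Proton shuttling by t-BuOH equilibrates the E and Z isomers of 15 through that dienolate and gives access to the α′-enolate at B4, which attacks the ester carbon B3 in a 6-(enolendo)-exo-trig Dieckmann closure; loss of methoxide gives the keto tautomer of 16, which aromatises at once, so the closure is irreversible. The closest known reaction types are the base-mediated Michael–Dieckmann [3+3] benzannulation of acetonedicarboxylates with alkynoates to resorcinols and the alkoxide-induced isomerisation of 4-alkoxy-6-alkyl-2-pyranones to 5-alkoxyresorcinols, which is the same closure onto a β-alkoxy enoate; new here are the ynol ether acceptor and a ketone donor activated only by its α-aryloxy groups. Regiochemistry is fixed by the reagents and not by selectivity on an arene: ring A sits on B1 because it rides on C3 of 14, rings C and D sit on B4 and B6 because both α-carbons of 5 carry them, and the B3 and B5 hydroxyls are the former ester and ketone carbonyls. The selectivity needed is C- over O-acylation in the closure; closure through the enolate oxygen would give an enol lactone that the released alkoxide can reopen, whereas closure through carbon ends in an aromatic phenoxide. Mono-addition is secured by 1:1 stoichiometry and slow addition of 14 to the preformed enolate. No stereocentre is created: the sp3 centre at B6 of 15 is racemic and is erased on aromatisation.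

**Step 8**
Reactants: 16 5-[2,4,6-tris(benzyloxy)phenoxy]-2,4-bis[3,4,5-tris(benzyloxy)phenoxy]benzene-1,3-diol
Product: 17 2,4-bis(3,4,5-trihydroxyphenoxy)-5-(2,4,6-trihydroxyphenoxy)benzene-1,3-diol (CNP0304743.0)
Conditions: H2 (1 atm), Pd(OH)2/C, THF/MeOH 1:1, rt; filtration and concentration under Ar
Reagents that add atoms: none
Why: Hydrogenolysis of nine aryl benzyl ethers under neutral conditions; diaryl ethers and the phenolic rings are not reduced at 1 atm and room temperature, and exclusion of air protects the pyrogallol rings.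

## Compound list

1 | 3,4,5-tris(benzyloxy)benzaldehyde | O=Cc1cc(OCc2ccccc2)c(OCc2ccccc2)c(OCc2ccccc2)c1 | starting material
2 | 3,4,5-tris(benzyloxy)phenyl formate | O=COc1cc(OCc2ccccc2)c(OCc2ccccc2)c(OCc2ccccc2)c1 | intermediate (not isolated)
3 | 3,4,5-tris(benzyloxy)phenol | Oc1cc(OCc2ccccc2)c(OCc2ccccc2)c(OCc2ccccc2)c1 | intermediate
4 | 1,3-dichloroacetone | ClCC(=O)CCl | starting material
5 | 1,3-bis[3,4,5-tris(benzyloxy)phenoxy]propan-2-one | O=C(COc1cc(OCc2ccccc2)c(OCc2ccccc2)c(OCc2ccccc2)c1)COc1cc(OCc2ccccc2)c(OCc2ccccc2)c(OCc2ccccc2)c1 | intermediate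
6 | 1,3,5-tris(benzyloxy)benzene | C(Oc1cc(OCc2ccccc2)cc(OCc2ccccc2)c1)c1ccccc1 | starting material
7 | N-[2,4,6-tris(benzyloxy)benzylidene]-N-methylmethanaminium chloride | C[N+](C)=Cc1c(OCc2ccccc2)cc(OCc2ccccc2)cc1OCc1ccccc1.[Cl-] | intermediate (not isolated)
8 | 2,4,6-tris(benzyloxy)benzaldehyde | O=Cc1c(OCc2ccccc2)cc(OCc2ccccc2)cc1OCc1ccccc1 | intermediate
9 | 2,4,6-tris(benzyloxy)phenyl formate | O=COc1c(OCc2ccccc2)cc(OCc2ccccc2)cc1OCc1ccccc1 | intermediate (not isolated)
10 | 2,4,6-tris(benzyloxy)phenol | Oc1c(OCc2ccccc2)cc(OCc2ccccc2)cc1OCc1ccccc1 | intermediate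
11 | 1,3,5-tris(benzyloxy)-2-{[(E)-1,2-dichloroethenyl]oxy}benzene | Cl/C=C(/Cl)Oc1c(OCc2ccccc2)cc(OCc2ccccc2)cc1OCc1ccccc1 | intermediate
12 | 1,3,5-tris(benzyloxy)-2-[(chloroethynyl)oxy]benzene | ClC#COc1c(OCc2ccccc2)cc(OCc2ccccc2)cc1OCc1ccccc1 | intermediate (not isolated)
13 | lithium [2,4,6-tris(benzyloxy)phenoxy]acetylide | [Li]C#COc1c(OCc2ccccc2)cc(OCc2ccccc2)cc1OCc1ccccc1 | intermediate (not isolated)
14 | methyl 3-[2,4,6-tris(benzyloxy)phenoxy]prop-2-ynoate | COC(=O)C#COc1c(OCc2ccccc2)cc(OCc2ccccc2)cc1OCc1ccccc1 | intermediate
15 | methyl (E)-5-oxo-3-[2,4,6-tris(benzyloxy)phenoxy]-4,6-bis[3,4,5-tris(benzyloxy)phenoxy]hex-2-enoate (racemic at C4; the closure-competent E isomer is drawn) | COC(=O)/C=C(/Oc1c(OCc2ccccc2)cc(OCc2ccccc2)cc1OCc1ccccc1)C(Oc1cc(OCc2ccccc2)c(OCc2ccccc2)c(OCc2ccccc2)c1)C(=O)COc1cc(OCc2ccccc2)c(OCc2ccccc2)c(OCc2ccccc2)c1 | intermediate (not isolated)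
16 | 5-[2,4,6-tris(benzyloxy)phenoxy]-2,4-bis[3,4,5-tris(benzyloxy)phenoxy]benzene-1,3-diol | Oc1cc(Oc2c(OCc3ccccc3)cc(OCc3ccccc3)cc2OCc2ccccc2)c(Oc2cc(OCc3ccccc3)c(OCc3ccccc3)c(OCc3ccccc3)c2)c(O)c1Oc1cc(OCc2ccccc2)c(OCc2ccccc2)c(OCc2ccccc2)c1 | intermediate
17 | 2,4-bis(3,4,5-trihydroxyphenoxy)-5-(2,4,6-trihydroxyphenoxy)benzene-1,3-diol | Oc1cc(O)c(Oc2cc(O)c(Oc3cc(O)c(O)c(O)c3)c(O)c2Oc2cc(O)c(O)c(O)c2)c(O)c1 | target

## Step count and risk

Total step count: 8. Longest linear sequence: 6 (steps 3, 4, 5, 6, 7, 8).

**Step 7 (key step, proposed new method).**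
- What may go wrong: the conjugate addition to the donor-substituted alkyne may be slow, so that the ynoate oligomerises or the enolate attacks the ester carbonyl. The sequence may also stall at the Michael adduct or close through the enolate oxygen (lactonisation), because the ester of 15 is a vinylogous carbonate of reduced electrophilicity.
- Fallback (known reaction types only), from ketone 5 and phenol 10, rejoining the route at 16 through 15:
  - Condensation of 5 with malonyl dichloride (CH2Cl2, rt) should give 4-hydroxy-5-[3,4,5-tris(benzyloxy)phenoxy]-6-{[3,4,5-tris(benzyloxy)phenoxy]methyl}-2H-pyran-2-one F1. Its single hydroxyl is the future B1 oxygen.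
  - Tosylation (TsCl, Et3N) should give the pyran-4-yl 4-methylbenzenesulfonate F2.
  - Addition–elimination with the phenoxide of 10 (Cs2CO3, MeCN) should give 4-[2,4,6-tris(benzyloxy)phenoxy]-5-[3,4,5-tris(benzyloxy)phenoxy]-6-{[3,4,5-tris(benzyloxy)phenoxy]methyl}-2H-pyran-2-one F3, the enol lactone of 15.
  - Methoxide in MeOH/THF at reflux should open F3 to 15 and drive the Dieckmann closure to 16. The sodium salt of 10 is added so that aryloxide exchange at the vinylogous position is degenerate.

**Step 6.**
- What may go wrong: the lithium aryloxyacetylide may decompose above about −40 °C, benzylic lithiation with Wittig rearrangement may compete, and the push–pull ynoate may hydrate during chromatography.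
- Fallback, from phenol 10, rejoining at 16 through 15: vinylic substitution of methyl 3,3-dichloroacrylate by the phenoxide of 10 (K2CO3, MeCN) should give methyl 3-chloro-3-[2,4,6-tris(benzyloxy)phenoxy]prop-2-enoate F4. The sodium enolate of 5 should displace its chloride by addition–elimination to give the same adduct 15, which closes to 16 under the conditions of step 7. No organolithium reagent and no alkyne are then needed.

**Step 8.**
- What may go wrong: hydrogenolysis may stop at partly debenzylated material as the polar product adsorbs on the catalyst, and the pyrogallol rings may be oxidised by air during filtration and concentration.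
- Fallback, from 16 to 17: after hydrogenolysis the crude filtrate is acetylated in the same flask (Ac2O, pyridine) to the undecaacetate F6, 2,4-bis(3,4,5-triacetoxyphenoxy)-5-(2,4,6-triacetoxyphenoxy)-1,3-phenylene diacetate. F6 is air-stable and can be purified on silica. Deacetylation with catalytic K2CO3 in degassed MeOH at 0 °C, followed by an acidic resin, should release 17.

**Step 2.**
- What may go wrong: base-induced self-condensation or Favorskii-type degradation of dichloroacetone may compete, and the reaction may stop after the first alkylation.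
- Fallback, from phenol 3 to ketone 5: reaction of 3 (2 equiv) with epichlorohydrin (K2CO3, DMF, 80 °C) should give 1,3-bis[3,4,5-tris(benzyloxy)phenoxy]propan-2-ol F5 through the glycidyl ether. Dess–Martin oxidation of F5 gives 5.

## Further compounds

F1 | step 7 | 4-hydroxy-5-[3,4,5-tris(benzyloxy)phenoxy]-6-{[3,4,5-tris(benzyloxy)phenoxy]methyl}-2H-pyran-2-one | O=c1cc(O)c(Oc2cc(OCc3ccccc3)c(OCc3ccccc3)c(OCc3ccccc3)c2)c(COc2cc(OCc3ccccc3)c(OCc3ccccc3)c(OCc3ccccc3)c2)o1
F2 | step 7 | 2-oxo-5-[3,4,5-tris(benzyloxy)phenoxy]-6-{[3,4,5-tris(benzyloxy)phenoxy]methyl}-2H-pyran-4-yl 4-methylbenzenesulfonate | Cc1ccc(S(=O)(=O)Oc2cc(=O)oc(COc3cc(OCc4ccccc4)c(OCc4ccccc4)c(OCc4ccccc4)c3)c2Oc2cc(OCc3ccccc3)c(OCc3ccccc3)c(OCc3ccccc3)c2)cc1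
F3 | step 7 | 4-[2,4,6-tris(benzyloxy)phenoxy]-5-[3,4,5-tris(benzyloxy)phenoxy]-6-{[3,4,5-tris(benzyloxy)phenoxy]methyl}-2H-pyran-2-one | O=c1cc(Oc2c(OCc3ccccc3)cc(OCc3ccccc3)cc2OCc2ccccc2)c(Oc2cc(OCc3ccccc3)c(OCc3ccccc3)c(OCc3ccccc3)c2)c(COc2cc(OCc3ccccc3)c(OCc3ccccc3)c(OCc3ccccc3)c2)o1
F4 | step 6 | methyl 3-chloro-3-[2,4,6-tris(benzyloxy)phenoxy]prop-2-enoate (E/Z mixture, Z isomer drawn) | COC(=O)/C=C(\Cl)Oc1c(OCc2ccccc2)cc(OCc2ccccc2)cc1OCc1ccccc1
F5 | step 2 | 1,3-bis[3,4,5-tris(benzyloxy)phenoxy]propan-2-ol | OC(COc1cc(OCc2ccccc2)c(OCc2ccccc2)c(OCc2ccccc2)c1)COc1cc(OCc2ccccc2)c(OCc2ccccc2)c(OCc2ccccc2)c1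
F6 | step 8 | 2,4-bis(3,4,5-triacetoxyphenoxy)-5-(2,4,6-triacetoxyphenoxy)-1,3-phenylene diacetate | CC(=O)Oc1cc(OC(C)=O)c(Oc2cc(OC(C)=O)c(Oc3cc(OC(C)=O)c(OC(C)=O)c(OC(C)=O)c3)c(OC(C)=O)c2Oc2cc(OC(C)=O)c(OC(C)=O)c(OC(C)=O)c2)c(OC(C)=O)c1
A1 | alternative 1 | 2,4-dibromo-3,5-bis(benzyloxy)phenol | Oc1cc(OCc2ccccc2)c(Br)c(OCc2ccccc2)c1Br
A2 | alternative 1 | 2-bromo-1,3,5-tris(benzyloxy)benzene | Brc1c(OCc2ccccc2)cc(OCc2ccccc2)cc1OCc1ccccc1
A3 | alternative 1 | 2,4-dibromo-3,5-bis(benzyloxy)phenyl 2,4,6-tris(benzyloxy)phenyl ether | Brc1c(OCc2ccccc2)cc(Oc2c(OCc3ccccc3)cc(OCc3ccccc3)cc2OCc2ccccc2)c(Br)c1OCc1ccccc1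
A4 | alternative 1 | 1,3-bis(benzyloxy)-5-[2,4,6-tris(benzyloxy)phenoxy]-2,4-bis[3,4,5-tris(benzyloxy)phenoxy]benzene | c1ccccc1COc1cc(Oc2c(OCc3ccccc3)cc(OCc3ccccc3)cc2OCc2ccccc2)c(Oc2cc(OCc3ccccc3)c(OCc3ccccc3)c(OCc3ccccc3)c2)c(OCc2ccccc2)c1Oc1cc(OCc2ccccc2)c(OCc2ccccc2)c(OCc2ccccc2)c1
A5 | alternative 2 | 2,4-difluoro-5-[2,4,6-tris(benzyloxy)phenoxy]benzene-1,3-dicarbaldehyde | O=Cc1cc(Oc2c(OCc3ccccc3)cc(OCc3ccccc3)cc2OCc2ccccc2)c(F)c(C=O)c1F
A6 | alternative 2 | 2,4-bis[3,4,5-tris(benzyloxy)phenoxy]-5-[2,4,6-tris(benzyloxy)phenoxy]benzene-1,3-dicarbaldehyde | O=Cc1cc(Oc2c(OCc3ccccc3)cc(OCc3ccccc3)cc2OCc2ccccc2)c(Oc2cc(OCc3ccccc3)c(OCc3ccccc3)c(OCc3ccccc3)c2)c(C=O)c1Oc1cc(OCc2ccccc2)c(OCc2ccccc2)c(OCc2ccccc2)c1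
A7 | alternative 3 | 2-(3,5-dihydroxyphenoxy)benzene-1,3,5-triol | Oc1cc(O)cc(Oc2c(O)cc(O)cc2O)c1
A8 | alternative 3 | benzene-1,2,3,5-tetrol | Oc1cc(O)c(O)c(O)c1
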